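## Structural features

The target, (2S,3S,6S,10R)-2,10-dibromo-3,7,11,11-tetramethylspiro[5.5]undec-7-en-3-ol (spiro[5.5]undecane locants are used throughout), is a chamigrene-type skeleton. Ring A (C6–C11) is a cyclohexene with the C7 methyl on the C7=C8 olefin, a secondary bromide at C10 and the gem-dimethyl carbon C11. Ring B (C1–C6) is a cyclohexane with a bromide at C2 and a methyl carbinol at C3, and the two rings share only the quaternary carbon C6. Of the four stereocentres, C2 and C3 are adjacent and form a trans bromohydrin, and C10 lies next to the quaternary C11. C6 is stereogenic only because ring B carries bromine at C2 and not at C4. In the ring B chair expected to be preferred (C11 equatorial and C7 axial on C6), the C2 bromide and C3 hydroxyl are equatorial and the C3 methyl is axial. The equatorial bromide can therefore be reached by equilibration, but the methyl must enter along the axial trajectory. The fragile groups are the β-bromo tertiary alcohol (epoxide closure or semipinacol shift with base or halophilic Lewis acids), the homoallylic C10 bromide (E2 toward C9, or re-ionisation with olefin participation) and the trisubstituted olefin (electrophiles). The real difficulty is that the C10–Br bond is neopentyl and cannot be made by displacement, that C6 and C11 are adjacent fully substituted carbons, and that C10 is insulated from the ring B stereocentres by C6 and C11. The key step uses the fact that C10 is homoallylic to C7=C8 within ring A (C10–C9–C8=C7). The bromide and the olefin are then the two ends of one cyclopropylcarbinyl cation, and joining C8 to C10 turns ring A into a bicyclo[3.1.0]hexane whose catalyst-set cyclopropane configuration becomes the C10 configuration.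

## Logic of the disconnections

17 ⇒ 16. The C3–CH3 bond is cut. The carbonyl left at C3 is the function that lets the C2 bromide be corrected by epimerisation and gives a ketone in a predictable chair. The methyl is a one-carbon reagent, so no steps are added. The forward step must deliver methyl axially to a ketone flanked by an equatorial bromide and must be non-basic, or HBr is lost or an epoxide forms.

16 ⇒ 14 (through 15). The C2–Br bond is cut. Introducing bromine through an enol derivative reduces "C2 or C4" to the position of one double bond, and that position defines C6. The forward step needs a bromine electrophile that takes the enol ether and not C7=C8, and a way from 15 to 16 that cannot move bromine to C4.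

14 ⇒ 13. The O–Si bond is cut and the C2=C3 enol double bond is returned to the ketone. C6 ceases to be a stereocentre and C10 is the only one left. Because C10 is already stereogenic, the two α-methylenes of 13 are diastereotopic rather than enantiotopic, but they differ only through that distant centre. The base, not the substrate, must therefore choose, and it must do so without E2 attack on the C10 bromide.

13 ⇒ 10. The C10–Br bond is cut, C8 is rejoined to C10, the C7=C8 π bond becomes a C7–OH bond and the C3 carbonyl returns to its dioxolane. Locants C2, C1, C6 and C5 of 10 correspond to C7, C8, C9 and C10 of 13. The cut is made here because no substitution can place bromine on a neopentyl carbon, whereas a bridged cation can be opened there. The gain is that a stereocentre next to a quaternary carbon becomes a cyclopropane stereocentre that a catalyst can set, and ring A becomes an easily formed five-membered ring. The forward step must open the internal ring-fusion bond and not the external one, with bromide, with inversion, and without a free secondary cation next to C11. The carbinol configuration of 10 is irrelevant, and the dioxolane is the right spectator because the same acid removes it.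

10 ⇒ 9. The C2–CH3 bond (bicyclic numbering) is cut. This is a one-carbon simplification to a ketone. The only demand is that a hindered, non-enolisable ketone accepts a small nucleophile.

9 ⇒ 8. The two cyclopropane bonds at C1 (C1–C5 and C1–C6) are cut. Both rings of the bicycle and both stereocentres disappear at once, leaving a diazoketone and a vinyl group on adjacent quaternary carbons. The copper carbenoid must select one face of a monosubstituted olefin and must add to it faster than it inserts into ring B C–H bonds.

8 ⇒ 6 (through 7). The C(O)–CHN2 bond is cut, which is a one-carbon homologation of a carboxylic acid. The forward step needs an acid activation that spares the ketal and an acylation at a carbonyl flanked by two quaternary carbons.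

6 ⇒ 3 (through 4 and 5). The bond between the two quaternary carbons (the future C6–C11 bond) is cut and an ester C–O bond is restored, a retro-[3,3] shift. This is the most congested bond of the target, and it is best made intramolecularly through a six-membered transition state. The forward step requires enolisation of an α-branched ester and rearrangement of a fully substituted ketene acetal onto the disubstituted allyl terminus.

3 ⇒ 1 + 2. The ester O–CH2 bond is cut. Both pieces are commercial, and the forward step only requires clean O-alkylation at the primary allylic carbon.

## Other disconnections considered

Alternative 1: The cut goes through the C8–C9 bond and the C10–Br bond of ring A, with ring B and its three stereocentres already complete. In the forward sense CuBr with tris(2-pyridylmethyl)amine would abstract bromine from the bromomethyl ketone A1. The α-keto radical would add 6-endo to the terminal vinyl carbon, and the secondary ring radical would take bromine back to give the dibromo spiro ketone A2.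
- In favour: the neopentyl C–Br bond arises by atom transfer, so no cation, no choice between cyclopropane bonds and no methyl migration are involved. A ring C–C bond and the C–Br bond form in one catalytic, redox-neutral step. 6-endo closure is the usual course when the carbonyl lies inside the forming ring, and the 5-exo carbon is neopentyl.
- Against: bromine is delivered to a planar radical, so C10 would be set only by remote substrate control across two quaternary carbons. The quaternary carbon of A1 is itself a stereocentre that must first be placed correctly relative to C2 and C3. C7 emerges as a hindered ketone that must still be converted to the methyl-bearing olefin, and the silyl ether must be removed.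
- Comparison: on structure this alternative is better, because its key step builds a ring bond and the chosen key step builds none. On regiochemistry it is the equal or better. On stereocontrol it is weaker, since the chosen opening is stereospecific and traces back to a catalyst. On step economy it is worse, because at least three operations follow A2, against three steps after 13 in the chosen plan, and A1 is far more elaborate than 10.

Alternative 2: The cut removes the C5–C6 bond and the C1=C2 bond of ring B. In the forward sense the dienolate of the bromo aldehyde A3 would add through its α-carbon to methyl vinyl ketone A4, and the methyl ketone would then condense onto the aldehyde to give the bromo spiro enone A5.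
- In favour: ring B comes from a four-carbon commodity in one flask. The enone of A5 also decides by constitution which α-carbon is functionalised: conjugate reduction with silyl trapping ([(Ph3P)CuH]6, then TMSCl) would lead directly to 14. On this point the alternative is better than the chosen plan, which needs a chiral amide.
- Against: the neopentyl bromide problem is not solved but moved into A3, whose enantioselective preparation by bromonium-induced polyene cyclisation is the hard part. The Michael step must create C6 between C7 and C11 at the α-carbon of a dienolate that can also react at its γ-carbon. Facial control would rest on the C10 bromide alone, and the basic condensation invites E2 loss of HBr.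
- Comparison: on structure it forms two ring bonds in the key step, which is better. On mechanism it is classical and equal in precedent, but less secure in diastereocontrol at C6. On step economy the endgame after A5 is three steps and so equal to the chosen one. The total is longer, because A3 has no short enantioselective source, whereas 13 is reached in six steps from commercial materials.

Alternative 3: The cut removes the C2–C3 and C4–C5 bonds of ring B, leading back to the spiro cyclobutanone A6 and the silylpropyne A7. In the forward sense Ni(cod)2 with a phosphine would couple the carbonyl and the alkyne in an oxanickelacycle, cleave one C(=O)–CH2 bond by β-carbon elimination and close the spiro silyl enone A8 by reductive elimination.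
- In favour: it is convergent and atom-economical, makes two C–C bonds, brings in the C3 methyl carbon, and the silyl group controls the orientation of the alkyne. On convergency and bond construction it is better than the chosen plan.
- Against: zerovalent nickel inserts into secondary C–Br bonds, so the C10 bromide of A6 is directly threatened. The oxygen of A8 sits at C2 instead of C3, so a carbonyl transposition, a C–O to C–Br exchange with inversion next to a tertiary carbinol, and a protodesilylation would all be needed. C6 depends on which of two diastereotopic C(=O)–CH2 bonds is cleaved, and A6 still requires the neopentyl bromide.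
- Comparison: mechanistically the ring expansion is equal in precedent for 3,3-disubstituted cyclobutanones, but it is less compatible with the bromide than the chosen step, which creates that bromide. On step economy it is worse, with at least five operations after A8 against three after 13.

Key step: step 6

Assumption: the antipode named for the lithium amide (step 7) is that expected by analogy with simpler substrates to give (6S)-14; if the sense of induction is opposite on this substrate, the mirror-image reagent is used with no other change.

## Route

Step 1
Reactants: 1 ketal acid 1,4-dioxaspiro[4.5]decane-8-carboxylic acid; 2 prenyl bromide 1-bromo-3-methylbut-2-ene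
Product: 3 prenyl ester 3-methylbut-2-en-1-yl 1,4-dioxaspiro[4.5]decane-8-carboxylate
Conditions: K2CO3, DMF, 23 °C
Reagents that add atoms: none
Why: O-alkylation of the carboxylate by SN2 at the primary allylic carbon; the basic medium leaves the dioxolane untouched and gives the allyl ester needed for the rearrangement in one operation.

Step 2
Reactants: 3 prenyl ester
Product: 6 8-(2-methylbut-3-en-2-yl)-1,4-dioxaspiro[4.5]decane-8-carboxylic acid, via silyl ketene acetal 4 (not isolated), via silyl ester 5 (not isolated)
Conditions: LiN(i-Pr)2, THF, −78 °C; TMSCl, −78 → 23 °C; toluene, 90 °C; then H2O, pH 5 buffer
Reagents that add atoms: none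
Why: Ireland–Claisen rearrangement: the ester enolate is trapped on oxygen as 4, and the chair-like [3,3] shift joins the ring carbon to the dimethyl-substituted allyl terminus, making the two adjacent quaternary carbons and the vinyl group intramolecularly. No stereocentre arises because the ring is symmetric, and 5 is hydrolysed at near-neutral pH so that the ketal survives.

Step 3
Reactants: 6 rearranged acid
Product: 8 2-diazo-1-[8-(2-methylbut-3-en-2-yl)-1,4-dioxaspiro[4.5]decan-8-yl]ethan-1-one, via acid chloride 7 (not isolated)
Conditions: Me2C=C(Cl)NMe2, CH2Cl2, 0 → 23 °C; then CH2N2 (3 equiv), Et2O, 0 → 23 °C
Reagents that add atoms: diazomethane, C=[N+]=[N-]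
Why: The α-chloroenamine forms the hindered acid chloride without free HCl, so the ketal is preserved, and acylation of diazomethane (first stage of the Arndt–Eistert sequence) gives the diazoketone. There is no α-hydrogen, so no ketene pathway competes, and excess diazomethane takes up the HCl.

Step 4
Reactants: 8 diazoketone
Product: 9 (1S,5R)-4,4-dimethylspiro[bicyclo[3.1.0]hexane-3,8'-[1,4]dioxaspiro[4.5]decan]-2-one
Conditions: (CuOTf)2·C6H6 (5 mol%), t-Bu-bisoxazoline (6 mol%, the enantiomer that gives the (1S,5R) ketone), CH2Cl2, 23 °C, slow addition of 8
Reagents that add atoms: none
Why: Loss of N2 gives a bisoxazoline-bound carbenoid of monovalent copper that adds to the vinyl group three atoms away (intramolecular cyclopropanation of a 1-diazohex-5-en-2-one); closure is helped by the gem-dialkyl effect of both tether carbons, and copper favours olefin addition over C–H insertion into ring B. The cis ring fusion is enforced by geometry, so C1 and C5 are set together by the ligand's choice of olefin face, intended as (1S,5R).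

Step 5
Reactants: 9 cyclopropyl ketone
Product: 10 (1S,2S,5R)-2,4,4-trimethylspiro[bicyclo[3.1.0]hexane-3,8'-[1,4]dioxaspiro[4.5]decan]-2-ol
Conditions: MeLi, Et2O, −78 → 0 °C; then H2O
Reagents that add atoms: methyllithium, [Li]C
Why: 1,2-Addition to a ketone that cannot enolise (one α-carbon is quaternary, the other a cyclopropane bridgehead); approach anti to the cyclopropane methylene should give the (2S) carbinol. This centre is planarised in step 6, so its configuration is of no consequence.

Step 6
Reactants: 10 spiro bicyclo[3.1.0]hexan-2-ol
Product: 13 (10R)-10-bromo-7,11,11-trimethylspiro[5.5]undec-7-en-3-one, via cyclopropylcarbinyl cation 11 (not isolated), via bromo ketal 12 (not isolated)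
Conditions: 48% aq. HBr (10 equiv), CH2Cl2, 0 → 23 °C, vigorous stirring
Reagents that add atoms: hydrogen bromide, Br; water, O
Why: Protonation and loss of water from the tertiary carbinol give cation 11, whose charge is shared with the two cyclopropane bonds at C1; bromide then attacks the ring-fusion carbon C5 from the side opposite the C1–C5 bond, so that this bond becomes the π bond of C7=C8 and C5 becomes C10. The closest known reaction type is the cyclopropylcarbinyl-to-homoallyl halide opening (Julia olefin synthesis) in its ring-enlarging form, as in the return of 3,5-cyclosteroid cations to 3-substituted 5-ene steroids and the thujyl-to-terpinen-4-yl change. Ring A is closed by enlargement and not by cyclisation: the zero-atom bridge of the bicyclo[3.1.0]hexane is cut and the former cyclopropane methylene stays bonded to both ends as C9, so the five-membered ring becomes six-membered. The one new stereocentre, C10, is controlled by the C5 configuration set in step 4, because the opening is an invertive, SN2-like displacement on a bridged ion, so (5R) maps onto (10R); re-ionisation of the homoallylic bromide would lead back to 11 and not to the epimer. The selectivity needed is cleavage of the internal C1–C5 bond instead of the external C1–C6 bond, and capture at C5 instead of at the carbinyl carbon. The substrate supports this because C5 is secondary and carries more charge than the primary C6, because only internal cleavage releases the strain of the fused bicycle, and because capture at the tertiary carbon or proton loss to an exocyclic methylene is reversible in HBr, leaving the strain-free homoallylic bromide as the sink. Since no free cation develops at C5, methyl migration from the neighbouring gem-dimethyl carbon should not intervene. The aqueous acid also hydrolyses the dioxolane in the same flask (12 to 13), so no separate deprotection is needed.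

Step 7
Reactants: 13 (R)-bromo spiro ketone
Product: 14 trimethyl{[(6S,10R)-10-bromo-7,11,11-trimethylspiro[5.5]undeca-2,7-dien-3-yl]oxy}silane
Conditions: lithium (R,R)-bis(1-phenylethyl)amide, LiCl, TMSCl (internal quench), THF, −78 °C
Reagents that add atoms: chlorotrimethylsilane, C[Si](C)(C)Cl
Why: Enantiopure lithium amide deprotonation with in situ silylation: the base removes one of the two diastereotopic axial α-hydrogens of the chair-biased ring B ketone (C11 equatorial), by analogy with the desymmetrisation of 4-tert-butylcyclohexanone, and TMSCl traps the enolate before it can equilibrate. The position of the enol double bond fixes C6 as (S); a minor regioisomer would be a diastereomer and separable downstream, and the low temperature should prevent E2 at C10.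

Step 8
Reactants: 14 silyl enol ether
Product: 16 (2S,6S,10R)-2,10-dibromo-7,11,11-trimethylspiro[5.5]undec-7-en-3-one, via axial bromo ketone 15 (not isolated)
Conditions: NBS, THF, −78 °C; then n-Bu4NBr (0.2 equiv), MeCN, 23 °C
Reagents that add atoms: N-bromosuccinimide, O=C1CCC(=O)N1Br
Why: Electrophilic bromination of the silyl enol ether, which should be far faster than attack on the hindered C7=C8 olefin, is expected to give mainly the axial bromide 15 by stereoelectronically favoured axial attack. Bromide-ion exchange (a degenerate Finkelstein-type SN2 at the α-keto carbon) then epimerises C2 to the equatorial bromide cis to C11, which avoids the syn-diaxial contact between bromine and C7. This mechanism cannot move bromine to C4, and the neopentyl C10 bromide should not exchange.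

Step 9
Reactants: 16 dibromo ketone
Product: 17 (2S,3S,6S,10R)-2,10-dibromo-3,7,11,11-tetramethylspiro[5.5]undec-7-en-3-ol
Conditions: Me3Al (4 equiv), toluene, −78 → 0 °C (16 added to the reagent); then aq. KNaC4H4O6 (potassium sodium tartrate)
Reagents that add atoms: trimethylaluminium, C[Al](C)C
Why: 1,2-Addition of an organoaluminium: with excess reagent in a hydrocarbon, methyl is transferred from a second aluminium to the aluminium-complexed carbonyl through a six-membered transition state along the axial trajectory, giving the axial methyl and equatorial alkoxide, that is (3S). The reagent is non-basic, so enolisation and loss of HBr are avoided, and the trans-diequatorial bromide and alkoxide cannot close to an epoxide.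

## Compound list

1 | 1,4-dioxaspiro[4.5]decane-8-carboxylic acid | OC(=O)C1CCC2(CC1)OCCO2 | starting material
2 | 1-bromo-3-methylbut-2-ene (prenyl bromide) | CC(C)=CCBr | starting material
3 | 3-methylbut-2-en-1-yl 1,4-dioxaspiro[4.5]decane-8-carboxylate | CC(C)=CCOC(=O)C1CCC2(CC1)OCCO2 | intermediate
4 | trimethyl{[(3-methylbut-2-en-1-yl)oxy](1,4-dioxaspiro[4.5]decan-8-ylidene)methoxy}silane (silyl ketene acetal of 3) | CC(C)=CCOC(O[Si](C)(C)C)=C1CCC2(CC1)OCCO2 | intermediate (not isolated)
5 | trimethylsilyl 8-(2-methylbut-3-en-2-yl)-1,4-dioxaspiro[4.5]decane-8-carboxylate | C=CC(C)(C)C1(C(=O)O[Si](C)(C)C)CCC2(CC1)OCCO2 | intermediate (not isolated)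
6 | 8-(2-methylbut-3-en-2-yl)-1,4-dioxaspiro[4.5]decane-8-carboxylic acid | C=CC(C)(C)C1(C(O)=O)CCC2(CC1)OCCO2 | intermediate
7 | 8-(2-methylbut-3-en-2-yl)-1,4-dioxaspiro[4.5]decane-8-carbonyl chloride | C=CC(C)(C)C1(C(Cl)=O)CCC2(CC1)OCCO2 | intermediate (not isolated)
8 | 2-diazo-1-[8-(2-methylbut-3-en-2-yl)-1,4-dioxaspiro[4.5]decan-8-yl]ethan-1-one | C=CC(C)(C)C1(C(=O)C=[N+]=[N-])CCC2(CC1)OCCO2 | intermediate
9 | (1S,5R)-4,4-dimethylspiro[bicyclo[3.1.0]hexane-3,8'-[1,4]dioxaspiro[4.5]decan]-2-one | O=C1[C@H]2C[C@H]2C(C)(C)C13CCC4(CC3)OCCO4 | intermediate
10 | (1S,2S,5R)-2,4,4-trimethylspiro[bicyclo[3.1.0]hexane-3,8'-[1,4]dioxaspiro[4.5]decan]-2-ol | C[C@]1(O)[C@H]2C[C@H]2C(C)(C)C13CCC4(CC3)OCCO4 | intermediate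
11 | tertiary cyclopropylcarbinyl cation formed from 10 by loss of hydroxide from C2, cyclopropane configuration unchanged | C[C+]1[C@H]2C[C@H]2C(C)(C)C13CCC4(CC3)OCCO4 | intermediate (not isolated)
12 | (12R)-12-bromo-9,13,13-trimethyl-1,4-dioxadispiro[4.2.5.2]pentadec-9-ene (13 with its C3 carbonyl still as the 1,3-dioxolane) | CC1=CC[C@@H](Br)C(C)(C)C12CCC3(CC2)OCCO3 | intermediate (not isolated)
13 | (10R)-10-bromo-7,11,11-trimethylspiro[5.5]undec-7-en-3-one | CC1=CC[C@@H](Br)C(C)(C)C12CCC(=O)CC2 | intermediate
14 | trimethyl{[(6S,10R)-10-bromo-7,11,11-trimethylspiro[5.5]undeca-2,7-dien-3-yl]oxy}silane | CC1=CC[C@@H](Br)C(C)(C)[C@]12CCC(O[Si](C)(C)C)=CC2 | intermediate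
15 | (2R,6S,10R)-2,10-dibromo-7,11,11-trimethylspiro[5.5]undec-7-en-3-one (C2 bromide axial, trans to C11) | CC1=CC[C@@H](Br)C(C)(C)[C@]12CCC(=O)[C@H](Br)C2 | intermediate (not isolated)
16 | (2S,6S,10R)-2,10-dibromo-7,11,11-trimethylspiro[5.5]undec-7-en-3-one (C2 bromide equatorial, cis to C11) | CC1=CC[C@@H](Br)C(C)(C)[C@]12CCC(=O)[C@@H](Br)C2 | intermediate
17 | (2S,3S,6S,10R)-2,10-dibromo-3,7,11,11-tetramethylspiro[5.5]undec-7-en-3-ol | CC1=CC[C@@H](Br)C(C)(C)[C@]12CC[C@](C)(O)[C@@H](Br)C2 | target

## Step count and least certain steps

Total step count: 9. Longest linear sequence: 9 steps (1 to 17).

Step 6 (key step). The most likely failure is opening of the wrong cyclopropane bond: the external C1–C6 bond is better aligned with the vacant orbital and its carbon is unhindered, so bromide may attack the methylene and leave a five-membered ring. Slower risks are addition of HBr across the new olefin on long exposure and leakage toward an open secondary cation followed by methyl migration. The fallback separates ring enlargement from C–Br formation. It sets out from 10, which in dilute aqueous HClO4 and dioxane would be captured reversibly by water under thermodynamic control (the thujyl to terpinen-4-ol pattern). This should give (10R)-10-hydroxy-7,11,11-trimethylspiro[5.5]undec-7-en-3-one F1, with the ketal lost in the same medium. An Appel reaction (Ph3P, CBr4, CH2Cl2) would then convert the alcohol to the bromide with retention through participation of the C7=C8 olefin, as in the conversion of cholesterol to cholesteryl bromide. Here the ion pair should collapse at the carbon the leaving group has just left. This fallback returns to the route at 13.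

Step 4. Enantioface discrimination may be insufficient, because a simple diazoketone with a monosubstituted olefin is a less responsive substrate for copper bisoxazoline catalysts than diazoesters; carbene dimerisation or C–H insertion may also erode the yield. The fallback replaces catalyst-controlled carbene transfer by reagent-controlled reduction followed by hydroxyl-directed cyclopropanation. It sets out from 6 through its chloride 7.
- Stille acylation with tributyl(vinyl)stannane and PdCl2(PPh3)2 would give the vinyl ketone 1-[8-(2-methylbut-3-en-2-yl)-1,4-dioxaspiro[4.5]decan-8-yl]prop-2-en-1-one F2.
- Ring-closing metathesis with (H2IMes)(PCy3)Cl2Ru=CHPh (second-generation Grubbs catalyst) would close the cyclopentenone 5,5-dimethylspiro[cyclopent-3-ene-1,8'-[1,4]dioxaspiro[4.5]decan]-2-one F3.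
- Corey–Bakshi–Shibata reduction would give (2S)-5,5-dimethylspiro[cyclopent-3-ene-1,8'-[1,4]dioxaspiro[4.5]decan]-2-ol F4. The oxazaborolidine antipode is chosen for the (S)-alcohol, expected to be the (R)-catalyst if the quaternary carbon acts as the large group.
- Simmons–Smith cyclopropanation with Et2Zn and CH2I2, directed syn to the hydroxyl, would give (1S,2S,5R)-4,4-dimethylspiro[bicyclo[3.1.0]hexane-3,8'-[1,4]dioxaspiro[4.5]decan]-2-ol F5.
- Dess–Martin oxidation would return to the route at 9.

Step 7. Discrimination between the two diastereotopic α-methylenes may be poor, because the only element that distinguishes them in the substrate is the remote C10 and the ring B chair may be less biased than assumed; partial enolate equilibration would erode the ratio further. The fallback changes the control element from a stoichiometric chiral base to a covalently bound chiral enamine. It sets out from 13, which would be brominated directly with a C2-symmetric trans-2,5-diphenylpyrrolidine catalyst (enantiomer giving the required C6 configuration) and 4,4-dibromo-2,6-di-tert-butylcyclohexa-2,5-dienone as the bromine donor. It returns to the route at 15, which is equilibrated to 16 with n-Bu4NBr as in the second stage of step 8. No new compound is involved (F0). In either mode the unwanted regioisomer is a diastereomer of 16 and can be removed by chromatography or crystallisation.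

Step 9. Facial selectivity of methyl transfer may be poor if the equatorial α-bromide perturbs the two-aluminium pathway, and the Lewis acid may assist ionisation of the α-bromide and trigger a semipinacol shift. The fallback makes the C3–O bond last instead of the C3–CH3 bond, and it also removes the dependence on the equilibration in step 8. It sets out from 14.
- MeLi would release the regiodefined lithium enolate, and PhNTf2 would convert it to the enol triflate (6S,10R)-10-bromo-7,11,11-trimethylspiro[5.5]undeca-2,7-dien-3-yl trifluoromethanesulfonate F6.
- Coupling with Me2CuLi would give the diene (6S,10R)-10-bromo-3,7,11,11-tetramethylspiro[5.5]undeca-2,7-diene F7.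
- NBS in aqueous THF should form the bromonium ion on the less hindered ring B olefin, and water should open it at the tertiary C3 in the anti sense, giving the trans bromohydrin.

This fallback returns to the route at 17. Its own weak point is the face on which the bromonium ion forms relative to C6.

## Further compounds

F1 | step 6 | (10R)-10-hydroxy-7,11,11-trimethylspiro[5.5]undec-7-en-3-one | CC1=CC[C@@H](O)C(C)(C)C12CCC(=O)CC2
F2 | step 4 | 1-[8-(2-methylbut-3-en-2-yl)-1,4-dioxaspiro[4.5]decan-8-yl]prop-2-en-1-one | C=CC(=O)C1(C(C)(C)C=C)CCC2(CC1)OCCO2
F3 | step 4 | 5,5-dimethylspiro[cyclopent-3-ene-1,8'-[1,4]dioxaspiro[4.5]decan]-2-one | O=C1C=CC(C)(C)C12CCC3(CC2)OCCO3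
F4 | step 4 | (2S)-5,5-dimethylspiro[cyclopent-3-ene-1,8'-[1,4]dioxaspiro[4.5]decan]-2-ol | O[C@H]1C=CC(C)(C)C12CCC3(CC2)OCCO3
F5 | step 4 | (1S,2S,5R)-4,4-dimethylspiro[bicyclo[3.1.0]hexane-3,8'-[1,4]dioxaspiro[4.5]decan]-2-ol | O[C@H]1[C@H]2C[C@H]2C(C)(C)C13CCC4(CC3)OCCO4
F0 | step 7 | none | none
F6 | step 9 | (6S,10R)-10-bromo-7,11,11-trimethylspiro[5.5]undeca-2,7-dien-3-yl trifluoromethanesulfonate | CC1=CC[C@@H](Br)C(C)(C)[C@]12CCC(OS(=O)(=O)C(F)(F)F)=CC2
F7 | step 9 | (6S,10R)-10-bromo-3,7,11,11-tetramethylspiro[5.5]undeca-2,7-diene | CC1=CC[C@@H](Br)C(C)(C)[C@]12CCC(C)=CC2
A1 | alternative 1 | bromomethyl ketone: 2-bromo-1-[3-bromo-4-methyl-1-(2-methylbut-3-en-2-yl)-4-(triethylsilyloxy)cyclohexyl]ethan-1-one, configured as in the SMILES | C=CC(C)(C)[C@@]1(C(=O)CBr)CC[C@](C)(O[Si](CC)(CC)CC)[C@@H](Br)C1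
A2 | alternative 1 | dibromo spiro ketone: 2,10-dibromo-3,11,11-trimethyl-3-(triethylsilyloxy)spiro[5.5]undecan-7-one, configured as in the SMILES | O=C1CC[C@@H](Br)C(C)(C)[C@]12CC[C@](C)(O[Si](CC)(CC)CC)[C@@H](Br)C2
A3 | alternative 2 | (5R)-5-bromo-2,6,6-trimethylcyclohex-2-ene-1-carbaldehyde | CC1=CC[C@@H](Br)C(C)(C)C1C=O
A4 | alternative 2 | but-3-en-2-one (methyl vinyl ketone) | CC(=O)C=C
A5 | alternative 2 | bromo spiro enone: 10-bromo-7,11,11-trimethylspiro[5.5]undeca-1,7-dien-3-one, configured as in the SMILES | CC1=CC[C@@H](Br)C(C)(C)[C@]12CCC(=O)C=C2
A6 | alternative 3 | (8R)-8-bromo-5,9,9-trimethylspiro[3.5]non-5-en-2-one | CC1=CC[C@@H](Br)C(C)(C)C12CC(=O)C2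
A7 | alternative 3 | trimethyl(prop-1-yn-1-yl)silane | CC#C[Si](C)(C)C
A8 | alternative 3 | spiro silyl enone: 10-bromo-3,7,11,11-tetramethyl-4-(trimethylsilyl)spiro[5.5]undeca-3,7-dien-2-one, configured as in the SMILES | CC1=CC[C@@H](Br)C(C)(C)[C@]12CC([Si](C)(C)C)=C(C)C(=O)C2
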